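**Retrosynthetic overview**
1. Aspergilol C ⇐ silyl ether 29 ⇐ enol phosphate 28. The cyclohexene alkene is carried as a ring ketone until the end; one Li/NH3 reduction reveals it and removes two sulfonyl auxiliaries.
2. Key disconnection, a (5+3) annulation of the cyclooctene: both bonds that tie the CH2–CH2–CH(CH3) bridge to the rest are cut, giving silyl enol ether/allylic carbonate 24 and the three-carbon ambiphile 9 (enal = Michael acceptor, bis-sulfonyl methine = soft nucleophile). Enabling feature: the bridge joins the cyclopentane CH that is allylic to the tetrasubstituted ring alkene (a π-allyl terminus) to the cyclohexene carbon that is α to a latent ketone (an enolate carbon); these two carbons are 1,5-related through the doubly allylic CH of the six-membered ring.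
3. 24 ⇐ trans-hydrindanone methyl ketone 20 + (S)-3-methylcyclopentenyl metal (4 → 21).
4. 20 ⇐ (R)-carvone: conjugate addition/aldol, ring-closing metathesis, hydroxyl-directed hydrogenation, epimerisation.
5. Ring order: cyclohexane (from carvone) → hydroxylated cyclopentane (RCM) → methylcyclopentene appended → cyclooctene last (step 14).

Key step: step 14

Remarks (assumptions on the chemistry):
- Own locants used in the text: C2=C3 tetrasubstituted alkene (C2 carries CH3, C3 is in the methylcyclopentane), C6 cyclopentane CH–CH3, C8 cyclopentane CH between C3 and C6, C9–C10–C11 bridge (C11 carries CH3), C13=C14 cyclohexene alkene (C13 bonded to C11), C26 the CH between C13 and C2. Hydrindane locants in names: C1 carbinol, C3 CH–iPr, C5 side-chain carbon, C7 ketone, C7a C–CH3; β is the face of the angular methyl.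
- The ligand antipode in step 1 and the organocatalyst antipode in step 14 are assumed to follow the facial sense of the closest precedents (cyclic enone/Grignard; indole/crotonaldehyde) and would be exchanged for the mirror image otherwise.
- 22–24 are carried as mixtures at the carbinol carbon and 25–27 as mixtures at C13; both centres become sp2 later and are written without configuration.

**Route**

Step 1
Reactants: 1 cyclopent-2-en-1-one
Product: 3 (S)-3-methylcyclopent-1-en-1-yl trifluoromethanesulfonate, via bromomagnesium enolate 2 (not isolated)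
Conditions: MeMgBr, CuBr·SMe2 (5 mol%), Josiphos ligand (6 mol%), t-BuOMe, −78 °C; then PhNTf2, THF, −78 → 0 °C
Reagents that add atoms: methylmagnesium bromide C[Mg]Br; N-phenylbis(trifluoromethanesulfonimide) O=S(=O)(N(c1ccccc1)S(=O)(=O)C(F)(F)F)C(F)(F)F
Why: Copper-catalysed asymmetric conjugate addition sets the methyl-bearing stereocentre under ligand control and forms the enolate regiospecifically next to it, so O-triflation fixes the ring alkene where ring A needs it.

Step 2
Reactants: 3 (S)-3-methylcyclopent-1-en-1-yl trifluoromethanesulfonate
Product: 4 (S)-trimethyl(3-methylcyclopent-1-en-1-yl)stannane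
Conditions: Me3SnSnMe3, Pd(PPh3)4 (5 mol%), LiCl, THF, 65 °C
Reagents that add atoms: hexamethylditin C[Sn](C)(C)[Sn](C)(C)C
Why: Palladium-catalysed stannylation of an enol triflate (Stille-type) should give the vinylstannane without touching the stereocentre or the alkene position.

Step 3
Reactants: 5 bis(phenylsulfonyl)methane; 6 allyl bromide
Product: 7 4,4-bis(phenylsulfonyl)but-1-ene
Conditions: NaH (1.0 equiv), DMF, 0 °C → rt
Reagents that add atoms: none
Why: SN2 C-alkylation of the doubly sulfone-stabilised carbanion with an allylic bromide should stop at monoalkylation with one equivalent of base.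

Step 4
Reactants: 7 4,4-bis(phenylsulfonyl)but-1-ene; 8 (E)-but-2-enal
Product: 9 (E)-5,5-bis(phenylsulfonyl)pent-2-enal
Conditions: Ru isopropoxybenzylidene catalyst (second generation, 5 mol%), 8 (5 equiv), CH2Cl2, 40 °C
Reagents that add atoms: none
Why: Olefin cross-metathesis of a terminal alkene with crotonaldehyde should give the (E)-enal, the thermodynamically favoured isomer under secondary metathesis.

Step 5
Reactants: 10 (R)-carvone; 11 2-bromo-3-methylbut-1-ene; 12 acrolein
Product: 15 keto alcohol triene (three-component adduct), via alkenyl Grignard reagent 13 (not isolated), via bromomagnesium enolate 14 (not isolated)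
Conditions: 11, Mg, THF, rt; CuBr·SMe2 (10 mol%), 10, THF, −40 °C; then 12, −78 °C
Reagents that add atoms: none
Why: Copper-catalysed 1,4-addition should occur anti to the isopropenyl group, the aldol reaction of the magnesium enolate with acrolein anti to the new alkenyl group (quaternary methyl centre, trans relationship of the future ring fusion), and a closed Zimmerman–Traxler transition state with the vinyl group equatorial should place the hydroxyl syn to the ring methyl.

Step 6
Reactants: 15 keto alcohol triene
Product: 16 trans-hydrindenone allylic alcohol (5α-isopropenyl)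
Conditions: Ru benzylidene catalyst (second generation, 5 mol%), toluene, 80 °C
Reagents that add atoms: none
Why: Ring-closing metathesis of the 1,6-diene should close the cyclopentene with loss of ethene and leave the isopropyl group on the new trisubstituted alkene, while the isopropenyl group cannot cyclise without forming a bridged ring.

Step 7
Reactants: 16 trans-hydrindenone allylic alcohol
Product: 17 5α-acetyl trans-hydrindenone allylic alcohol
Conditions: K2OsO4·2H2O (2 mol%), NaIO4, 2,6-lutidine, dioxane/H2O, 0 °C → rt
Reagents that add atoms: sodium periodate [Na+].[O-]I(=O)(=O)=O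
Why: Lemieux–Johnson cleavage should attack the unhindered 1,1-disubstituted isopropenyl alkene faster than the ring alkene, which is shielded by the isopropyl group and the ring fusion, and give the methyl ketone.

Step 8
Reactants: 17 5α-acetyl trans-hydrindenone allylic alcohol
Product: 18 5α-acetyl-1β-hydroxy-3α-isopropyl trans-hydrindan-7-one
Conditions: [Ir(cod)(PCy3)(py)]PF6 (5 mol%), H2 (1 atm), CH2Cl2, rt
Reagents that add atoms: none
Why: Hydroxyl-directed hydrogenation should deliver hydrogen to the alkene face syn to the allylic hydroxyl, which sets the isopropyl-bearing centre trans to the angular methyl and leaves the ketones untouched.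

Step 9
Reactants: 18 5α-acetyl-1β-hydroxy-3α-isopropyl trans-hydrindan-7-one
Product: 19 TBS ether of 18
Conditions: TBSOTf, 2,6-lutidine, CH2Cl2, −78 → 0 °C
Reagents that add atoms: tert-butyldimethylsilyl trifluoromethanesulfonate CC(C)(C)[Si](C)(C)OS(=O)(=O)C(F)(F)F
Why: Silylation of the hindered secondary alcohol with a silyl triflate protects it for the basic and organometallic steps and blocks retro-aldol cleavage of the β-hydroxy ketone.

Step 10
Reactants: 19 TBS ether (5α-acetyl)
Product: 20 5β-acetyl epimer (equatorial acetyl)
Conditions: DBU, toluene, 60 °C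
Reagents that add atoms: none
Why: Base-mediated epimerisation α to the methyl ketone should move the acetyl group from the axial to the equatorial position of the locked trans-hydrindanone (thermodynamic control), giving the configuration of the doubly allylic carbon C26.

Step 11
Reactants: 20 5β-acetyl trans-hydrindanone TBS ether; 4 (S)-trimethyl(3-methylcyclopent-1-en-1-yl)stannane
Product: 22 tertiary allylic alcohol, via vinyllithium 21 (not isolated)
Conditions: 4, MeLi, THF, −78 °C; LaCl3·2LiCl; then 20, −78 °C
Reagents that add atoms: none
Why: Tin–lithium exchange keeps the alkene position, and lanthanum-mediated 1,2-addition should take place at the unhindered methyl ketone rather than at the ring ketone flanked by the quaternary carbon, with no control needed at the new carbinol carbon because both epimers give the same π-allyl complex in step 14.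

Step 12
Reactants: 22 tertiary allylic alcohol
Product: 23 tertiary allylic methyl carbonate
Conditions: LiHMDS (1.05 equiv), THF, −78 °C; then ClCO2Me
Reagents that add atoms: methyl chloroformate COC(=O)Cl
Why: One equivalent of base deprotonates the alcohol in preference to the ketone, and O-acylation of the alkoxide installs the leaving group for the palladium step.

Step 13
Reactants: 23 tertiary allylic methyl carbonate
Product: 24 trimethylsilyl enol ether of 23
Conditions: LDA, TMSCl (in situ), THF, −78 °C
Reagents that add atoms: chlorotrimethylsilane C[Si](C)(C)Cl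
Why: The ring ketone has α-hydrogens on one side only, so kinetic deprotonation with in situ silylation should give a single silyl enol ether whose nucleophilic carbon is C13.

Step 14
Reactants: 24 trimethylsilyl enol ether carbonate; 9 (E)-5,5-bis(phenylsulfonyl)pent-2-enal
Product: 26 tetracyclic keto aldehyde bis-sulfone, via Michael adduct aldehyde 25 (not isolated)
Conditions: (2R,5R)-5-benzyl-2-tert-butyl-3-methylimidazolidin-4-one·TFA (20 mol%), CH2Cl2/H2O (20:1), −20 °C; then Et3N, Pd2(dba)3·CHCl3 (5 mol%), dppe (12 mol%), THF (0.005 M), 50 °C
Reagents that add atoms: none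
Why: Stage 1 is an iminium-activated Mukaiyama–Michael addition: the imidazolidinone condenses with enal 9, the silyl enol ether adds through C13 to the β-carbon (C11), and hydrolysis returns the catalyst, the ring ketone and aldehyde 25; in stage 2 Pd(0) ionises the tertiary allylic carbonate to a π-allyl complex, the liberated methoxide deprotonates the bis-sulfonyl methine (C9), and the soft carbanion attacks the secondary allyl terminus C8 anti to palladium. The closest known reaction types are organocatalytic Mukaiyama–Michael additions of silyl enol ethers to enals and Tsuji–Trost medium-ring cyclisations with sulfone-stabilised carbanions. The eight-membered ring closes in the endo mode of an intramolecular Tsuji–Trost reaction (attack at the allyl terminus remote from the tether), which puts the new tetrasubstituted C2=C3 alkene inside the ring and so fixes its geometry (C26 cis to C8). C11 is set by the catalyst, whose benzyl group shields one enal face; C8 is set by the anti/anti course of ionisation and attack, with palladium expected on the allyl face away from the neighbouring C6 methyl so that C9 enters syn to that methyl; C13 forms without control and is erased in step 16. The step needs attack at C8 rather than C2 (which would give a six-membered ring with a quaternary centre) and cyclisation rather than oligomerisation: the tertiary terminus and the bulky nucleophile disfavour C2, and high dilution favours ring closure.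

Step 15
Reactants: 26 tetracyclic keto aldehyde bis-sulfone
Product: 27 tetracyclic ketone bis-sulfone
Conditions: [Rh(dppp)2]Cl (5 mol%), diglyme, 150 °C
Reagents that add atoms: none
Why: Rhodium-catalysed decarbonylation (Tsuji–Wilkinson type) of the primary aldehyde should excise the formyl carbon and leave the methyl group of the bridge without touching the C11 stereocentre.

Step 16
Reactants: 27 tetracyclic ketone bis-sulfone
Product: 28 enol diethyl phosphate
Conditions: KHMDS, THF, −78 °C; then ClP(O)(OEt)2
Reagents that add atoms: diethyl chlorophosphate CCOP(=O)(Cl)OCC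
Why: The ketone can enolise only towards C13, so O-phosphorylation of its potassium enolate should give a single enol phosphate with the double bond where the C13=C14 alkene of the target lies.

Step 17
Reactants: 28 enol diethyl phosphate
Product: 29 aspergilol C TBS ether
Conditions: Li, NH3(l), THF, t-BuOH, −78 °C
Reagents that add atoms: none
Why: Dissolving-metal reduction should cleave the enol phosphate C–O bond to the alkene and remove both sulfonyl groups by reductive desulfonylation in one operation, while the isolated tri- and tetrasubstituted alkenes and the silyl ether are inert.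

Step 18
Reactants: 29 aspergilol C TBS ether
Product: 30 aspergilol C
Conditions: TBAF, THF, 50 °C
Reagents that add atoms: none
Why: Fluoride-mediated cleavage of the silyl ether releases the secondary alcohol of the target.

**Compound list**
1 | cyclopent-2-en-1-one | O=C1CCC=C1 | starting material
2 | bromomagnesium (S)-3-methylcyclopent-1-en-1-olate | Br[Mg]OC1=C[C@@H](C)CC1 | intermediate
3 | (S)-3-methylcyclopent-1-en-1-yl trifluoromethanesulfonate | FC(F)(F)S(=O)(=O)OC1=C[C@@H](C)CC1 | intermediate
4 | (S)-trimethyl(3-methylcyclopent-1-en-1-yl)stannane | C[Sn](C)(C)C1=C[C@@H](C)CC1 | intermediate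
5 | bis(phenylsulfonyl)methane | O=S(=O)(CS(=O)(=O)c1ccccc1)c1ccccc1 | starting material
6 | allyl bromide | C=CCBr | starting material
7 | 4,4-bis(phenylsulfonyl)but-1-ene | C=CCC(S(=O)(=O)c1ccccc1)S(=O)(=O)c1ccccc1 | intermediate
8 | (E)-but-2-enal (crotonaldehyde) | C/C=C/C=O | starting material
9 | (E)-5,5-bis(phenylsulfonyl)pent-2-enal | O=C/C=C/CC(S(=O)(=O)c1ccccc1)S(=O)(=O)c1ccccc1 | intermediate
10 | (R)-carvone | CC(=C)[C@@H]1CC=C(C)C(=O)C1 | starting material
11 | 2-bromo-3-methylbut-1-ene | C=C(Br)C(C)C | starting material
12 | acrolein | C=CC=O | starting material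
13 | (3-methylbut-1-en-2-yl)magnesium bromide | C=C([Mg]Br)C(C)C | intermediate
14 | bromomagnesium enolate of the 1,4-adduct (alkenyl group trans to isopropenyl) | C1C(O[Mg]Br)=C(C)[C@H](C(=C)C(C)C)C[C@H]1C(C)=C | intermediate
15 | 2-(1-hydroxyprop-2-enyl)-2-methyl-3-(3-methylbut-1-en-2-yl)-5-(prop-1-en-2-yl)cyclohexanone; 3-alkenyl trans to 5-isopropenyl, hydroxyallyl trans to 3-alkenyl, OH syn to ring methyl | C1C(=O)[C@@](C)([C@H](O)C=C)[C@H](C(=C)C(C)C)C[C@H]1C(C)=C | intermediate
16 | trans-fused 1β-hydroxy-3-isopropyl-7aβ-methyl-5α-(prop-1-en-2-yl)-1,3a,4,5,6,7a-hexahydroinden-7-one (3aα-H) | C1C(=O)[C@@]2(C)[C@H](O)C=C(C(C)C)[C@@H]2C[C@H]1C(C)=C | intermediate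
17 | 5α-acetyl analogue of 16 | C1C(=O)[C@@]2(C)[C@H](O)C=C(C(C)C)[C@@H]2C[C@H]1C(C)=O | intermediate
18 | 5α-acetyl-1β-hydroxy-3α-isopropyl-7aβ-methyl-trans-octahydroinden-7-one | C1C(=O)[C@@]2(C)[C@H](O)C[C@@H](C(C)C)[C@@H]2C[C@H]1C(C)=O | intermediate
19 | 1β-TBS ether of 18 (acetyl axial, 5α) | C1C(=O)[C@@]2(C)[C@H](O[Si](C)(C)C(C)(C)C)C[C@@H](C(C)C)[C@@H]2C[C@H]1C(C)=O | intermediate
20 | 5β-acetyl epimer of 19 (acetyl equatorial) | C1C(=O)[C@@]2(C)[C@H](O[Si](C)(C)C(C)(C)C)C[C@@H](C(C)C)[C@@H]2C[C@@H]1C(C)=O | intermediate
21 | (S)-(3-methylcyclopent-1-en-1-yl)lithium | [Li]C1=C[C@@H](C)CC1 | intermediate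
22 | tertiary allylic alcohol: 5β-[1-hydroxy-1-((S)-3-methylcyclopent-1-enyl)ethyl] hydrindanone TBS ether (both carbinol epimers) | C1C(=O)[C@@]2(C)[C@H](O[Si](C)(C)C(C)(C)C)C[C@@H](C(C)C)[C@@H]2C[C@@H]1C(C)(O)C3=C[C@@H](C)CC3 | intermediate
23 | methyl carbonate of 22 | C1C(=O)[C@@]2(C)[C@H](O[Si](C)(C)C(C)(C)C)C[C@@H](C(C)C)[C@@H]2C[C@@H]1C(C)(OC(=O)OC)C3=C[C@@H](C)CC3 | intermediate
24 | 7-trimethylsilyloxy-Δ6 silyl enol ether of 23 | C1=C(O[Si](C)(C)C)[C@@]2(C)[C@H](O[Si](C)(C)C(C)(C)C)C[C@@H](C(C)C)[C@@H]2C[C@@H]1C(C)(OC(=O)OC)C3=C[C@@H](C)CC3 | intermediate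
25 | Michael adduct: hydrindanone carbonate carrying at C6 the (R)-1-(2-oxoethyl)-3,3-bis(phenylsulfonyl)propyl group (C6 epimers) | C1([C@H](CC=O)CC(S(=O)(=O)c4ccccc4)S(=O)(=O)c5ccccc5)C(=O)[C@@]2(C)[C@H](O[Si](C)(C)C(C)(C)C)C[C@@H](C(C)C)[C@@H]2C[C@@H]1C(C)(OC(=O)OC)C3=C[C@@H](C)CC3 | intermediate
26 | 5-8-6-5 tetracyclic keto aldehyde bis-sulfone (C13 epimers; CH2CHO in place of the bridge methyl) | C/C1=C2\CC[C@H](C)[C@@H]2C(S(=O)(=O)c4ccccc4)(S(=O)(=O)c5ccccc5)C[C@@H](CC=O)C2C(=O)[C@@]3(C)[C@H](O[Si](C)(C)C(C)(C)C)C[C@@H](C(C)C)[C@@H]3C[C@@H]21 | intermediate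
27 | 5-8-6-5 tetracyclic ketone bis-sulfone (C13 epimers) | C/C1=C2\CC[C@H](C)[C@@H]2C(S(=O)(=O)c4ccccc4)(S(=O)(=O)c5ccccc5)C[C@@H](C)C2C(=O)[C@@]3(C)[C@H](O[Si](C)(C)C(C)(C)C)C[C@@H](C(C)C)[C@@H]3C[C@@H]21 | intermediate
28 | enol diethyl phosphate of 27 | C/C1=C2\CC[C@H](C)[C@@H]2C(S(=O)(=O)c4ccccc4)(S(=O)(=O)c5ccccc5)C[C@@H](C)C2=C(OP(=O)(OCC)OCC)[C@@]3(C)[C@H](O[Si](C)(C)C(C)(C)C)C[C@@H](C(C)C)[C@@H]3C[C@@H]21 | intermediate
29 | aspergilol C tert-butyldimethylsilyl ether | C/C1=C2\CC[C@H](C)[C@@H]2CC[C@@H](C)C2=C[C@@]3(C)[C@H](O[Si](C)(C)C(C)(C)C)C[C@@H](C(C)C)[C@@H]3C[C@@H]21 | intermediate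
30 | aspergilol C | C/C1=C2\CC[C@H](C)[C@@H]2CC[C@@H](C)C2=C[C@@]3(C)[C@H](O)C[C@@H](C(C)C)[C@@H]3C[C@@H]21 | target

**Step count and risks**
Total: 18 steps. Longest linear sequence: 14 steps (steps 5–18, from (R)-carvone).

Most likely to fail:

1. Step 14. The eight-membered ring closure may be slow enough for β-hydride elimination of the tertiary π-allyl complex to a diene to take over, or the carbanion may attack the wrong allyl face at the cyclopentane carbon. The fallback inverts the order of the two bond formations and sets out from carbonate 23 and enal 9. Intermolecular Tsuji–Trost alkylation of the sodium salt of 9 (NaH, Pd(PPh3)4, THF; a chiral diphosphine could be used to steer the allyl face) would form the cyclopentane–C(SO2Ph)2 bond first and, after separation of the alkene isomers, give the keto enal F1. The ring would then be closed at the other bond by an intramolecular Michael addition of the ring ketone to the tethered enal under secondary-amine catalysis (diarylprolinol silyl ether, benzoic acid), which comes back to the route at 26.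

2. Step 5. Diastereocontrol at the carbinol carbon may be incomplete in the aldol reaction of the tetrasubstituted magnesium enolate, with partial retro-aldol on warming. The fallback sets the carbinol centre by reduction instead: it sets out from 16 (carried through step 6 as the epimer mixture), oxidises the allylic alcohol with MnO2 to the cyclopentenone F2, and reduces it under Luche conditions (NaBH4, CeCl3, MeOH, −78 °C). Hydride should attack the enone carbonyl from the face opposite the angular methyl and spare the hindered saturated ketone, which comes back to the route at 16 as the single 1β-alcohol.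

3. Step 7. The osmium-catalysed cleavage may not distinguish the isopropenyl group from the ring alkene, so the cyclopentene is over-oxidised. The fallback unveils the methyl ketone before any other alkene is present and sets out from carvone 10. Ozonolysis (O3, CH2Cl2/MeOH, −78 °C; Me2S; the enone alkene is inert) should give the acetyl enone F3, and acetalisation of the saturated ketone (ethylene glycol, PPTS) the dioxolane F4. The conditions of steps 5, 6 and 8 applied to F4 would give the adduct F5, the cyclopentenol F6 and, after directed hydrogenation, the saturated ketal F7. Mild acid (PPTS, acetone/water) would then release the methyl ketone and come back to the route at 18.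

Further compounds
F1 | step 14 | keto enal from intermolecular allylic alkylation of 9 with 23 (tetrasubstituted alkene with the hydrindanyl group cis to the substituted cyclopentane carbon) | C/C(=C1\CC[C@H](C)[C@@H]1C(S(=O)(=O)c2ccccc2)(S(=O)(=O)c2ccccc2)C/C=C/C=O)[C@@H]1CC(=O)[C@@]2(C)[C@H](O[Si](C)(C)C(C)(C)C)C[C@@H](C(C)C)[C@@H]2C1
F2 | step 5 | trans-fused 3-isopropyl-7a-methyl-5α-(prop-1-en-2-yl)-4,5,6,7a-tetrahydro-3aH-indene-1,7-dione | C1C(=O)[C@@]2(C)C(=O)C=C(C(C)C)[C@@H]2C[C@H]1C(C)=C
F3 | step 7 | (R)-5-acetyl-2-methylcyclohex-2-en-1-one | CC(=O)[C@@H]1CC=C(C)C(=O)C1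
F4 | step 7 | (R)-2-methyl-5-(2-methyl-1,3-dioxolan-2-yl)cyclohex-2-en-1-one | CC2(OCCO2)[C@@H]1CC=C(C)C(=O)C1
F5 | step 7 | dioxolane analogue of 15 | C1C(=O)[C@@](C)([C@H](O)C=C)[C@H](C(=C)C(C)C)C[C@H]1C2(C)OCCO2
F6 | step 7 | dioxolane analogue of 16 | C1C(=O)[C@@]2(C)[C@H](O)C=C(C(C)C)[C@@H]2C[C@H]1C3(C)OCCO3
F7 | step 7 | dioxolane of 18 | C1C(=O)[C@@]2(C)[C@H](O)C[C@@H](C(C)C)[C@@H]2C[C@H]1C3(C)OCCO3
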